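## Retrosynthetic overview

1. Target 16 ⇐ hydroxyl-directed epoxidation of the exocyclic C8=C14 alkene of bicyclic cis-diol 15 (oxirane made last).
2. 15 ⇐ key step: reductive pinacol coupling of dialdehyde 14 on low-valent titanium, joining the two carbonyl carbons C9 and C10 (both electrophilic, each reacting as a metal-bound ketyl). This closes the seven-membered ring and sets C9 and C10.
3. 14 ⇐ ester 11 by N-oxide oxidation (C9–Cl → CHO) and ozonolysis (2-methylpropenyl → C10 aldehyde); 11 ⇐ aldehyde 7 + 3-chloro-2-(chloromethyl)prop-1-ene 8 (chelation-controlled Barbier allylation sets C6), then isovalerylation.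
4. 7 ⇐ diol 6 ⇐ ketone 5 (isopropyl addition sets C4); 5 ⇐ 3-methylcyclopent-2-enone 1 + alkenyl nucleophile 2 + CH2O (catalytic asymmetric conjugate addition/aldol sets C1 and C5).
5. Ring order: the five-membered ring is bought in 1, the seven-membered ring is formed in the pinacol step, the oxirane last.

Assumption: atom labels follow daucane numbering (C1 methyl-bearing ring-fusion carbon, C4 isopropyl carbinol, C5 ring-fusion CH, C6 ester carbinol, C7 CH2, C8/C14 oxirane carbons, C9 and C10 diol carbons); the target SMILES is read as (1S,4R,5S,6S,8S,9S,10S).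

## Route

Step 1
Reactants: 1 3-methylcyclopent-2-en-1-one; 2 2-methylprop-1-en-1-ylmagnesium bromide
Product: 5 (2S,3R)-2-(hydroxymethyl)-3-methyl-3-(2-methylprop-1-en-1-yl)cyclopentan-1-one, via alkenylalane 3 (not isolated), via aluminium enolate 4 (not isolated)
Conditions: 2, Me2AlCl, Et2O, 0 °C; then 1, Cu(O2CC4H3S) (5 mol %), chiral aminophosphine Ph2P–N[CH(CH3)(2-naphthyl)]2 (10 mol %, enantiomer chosen to give 3R), Et2O, −30 °C; then CH2O (monomer in THF, 1.2 equiv), −78 °C; aq. NH4Cl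
Reagents that add atoms: formaldehyde, C=O
Why: Copper-catalysed asymmetric conjugate addition of an alkenylalane to the β-methyl enone sets the quaternary C1 under ligand control (3R), and the regiodefined aluminium enolate then undergoes an aldol reaction with formaldehyde on the face opposite the bulky 2-methylpropenyl group, so CH2OH ends up cis to the methyl group (2S).

Step 2
Reactants: 5 (2S,3R)-2-(hydroxymethyl)-3-methyl-3-(2-methylprop-1-en-1-yl)cyclopentan-1-one
Product: 6 (1R,2S,3R)-2-(hydroxymethyl)-3-methyl-3-(2-methylprop-1-en-1-yl)-1-(propan-2-yl)cyclopentan-1-ol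
Conditions: iPrMgCl (3 equiv), CeCl3 (3 equiv, dried), THF, −78 → −20 °C; aq. NH4Cl
Reagents that add atoms: isopropylmagnesium chloride, CC(C)[Mg]Cl
Why: Organocerium (Imamoto-type) 1,2-addition suppresses enolisation, retro-aldol loss of formaldehyde and β-hydride reduction, and the isopropyl group enters the cyclopentanone anti to the adjacent C5 substituent, giving the tertiary alcohol cis to CH2OH (1R).

Step 3
Reactants: 6 (1R,2S,3R)-2-(hydroxymethyl)-3-methyl-3-(2-methylprop-1-en-1-yl)-1-(propan-2-yl)cyclopentan-1-ol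
Product: 7 (1R,2R,5R)-2-hydroxy-5-methyl-5-(2-methylprop-1-en-1-yl)-2-(propan-2-yl)cyclopentane-1-carbaldehyde
Conditions: TEMPO (10 mol %), PhI(OAc)2 (1.1 equiv), CH2Cl2, 0 → 25 °C; used at once
Reagents that add atoms: none
Why: Oxoammonium (TEMPO) oxidation is selective for the primary alcohol, leaves the tertiary alcohol and the trisubstituted alkene alone and is nearly neutral, which spares the retro-aldol-prone β-hydroxy aldehyde; C5 is unchanged and already sits in its preferred configuration (formyl trans to isopropyl and to the alkenyl group).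

Step 4
Reactants: 7 (1R,2R,5R)-2-hydroxy-5-methyl-5-(2-methylprop-1-en-1-yl)-2-(propan-2-yl)cyclopentane-1-carbaldehyde; 8 3-chloro-2-(chloromethyl)prop-1-ene
Product: 10 (1R,2S,3R)-2-[(1S)-3-(chloromethyl)-1-hydroxybut-3-en-1-yl]-3-methyl-3-(2-methylprop-1-en-1-yl)-1-(propan-2-yl)cyclopentan-1-ol, via allylzinc chloride 9 (not isolated)
Conditions: 8 (3 equiv), Zn dust (2 equiv), THF/sat. aq. NH4Cl (1:1), 0 → 25 °C
Reagents that add atoms: none
Why: Aqueous zinc Barbier allylation in which the allylzinc attacks the aldehyde held syn to the tertiary hydroxyl by zinc chelation/hydrogen bonding (Cram-chelate model) from the H-5 face, anti to quaternary C1, which sets C6 as S; excess dichloride keeps the second C–Cl bond intact.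

Step 5
Reactants: 10 (1R,2S,3R)-2-[(1S)-3-(chloromethyl)-1-hydroxybut-3-en-1-yl]-3-methyl-3-(2-methylprop-1-en-1-yl)-1-(propan-2-yl)cyclopentan-1-ol
Product: 11 (1S)-3-(chloromethyl)-1-[(1S,2R,5R)-2-hydroxy-5-methyl-5-(2-methylprop-1-en-1-yl)-2-(propan-2-yl)cyclopentyl]but-3-en-1-yl 3-methylbutanoate
Conditions: 3-methylbutanoic anhydride (1.5 equiv), Et3N (2 equiv), DMAP (10 mol %), CH2Cl2, 0 → 25 °C
Reagents that add atoms: 3-methylbutanoic anhydride, CC(C)CC(=O)OC(=O)CC(C)C
Why: DMAP-catalysed acyl transfer esterifies the only secondary hydroxyl while the tertiary C4 hydroxyl is inert, and the ester is installed now because the later C9 and C10 hydroxyls could not be distinguished from C6–OH; no stereocentre is touched.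

Step 6
Reactants: 11 (1S)-3-(chloromethyl)-1-[(1S,2R,5R)-2-hydroxy-5-methyl-5-(2-methylprop-1-en-1-yl)-2-(propan-2-yl)cyclopentyl]but-3-en-1-yl 3-methylbutanoate
Product: 12 (1S)-3-formyl-1-[(1S,2R,5R)-2-hydroxy-5-methyl-5-(2-methylprop-1-en-1-yl)-2-(propan-2-yl)cyclopentyl]but-3-en-1-yl 3-methylbutanoate
Conditions: N-methylmorpholine N-oxide (4 equiv), NaI (10 mol %), NaHCO3 (2 equiv), MeCN, 40 °C
Reagents that add atoms: N-methylmorpholine N-oxide, C[N+]1([O-])CCOCC1
Why: Ganem/Kornblum-type N-oxide oxidation in which the amine-oxide oxygen displaces the allylic chloride (SN2 and SN2' give the same constitution because C9 and C14 are equivalent) and base-induced fragmentation of the alkoxyammonium ion gives the 2-substituted acrolein without touching the ester, the tertiary alcohol or the trisubstituted alkene.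

Step 7
Reactants: 12 (1S)-3-formyl-1-[(1S,2R,5R)-2-hydroxy-5-methyl-5-(2-methylprop-1-en-1-yl)-2-(propan-2-yl)cyclopentyl]but-3-en-1-yl 3-methylbutanoate
Product: 14 (1S)-3-formyl-1-[(1S,2R,5S)-5-formyl-2-hydroxy-5-methyl-2-(propan-2-yl)cyclopentyl]but-3-en-1-yl 3-methylbutanoate, via ozonide 13 (not isolated)
Conditions: O3 (1.0 equiv), CH2Cl2, −78 °C; then PPh3 (1.2 equiv), −78 → 25 °C
Reagents that add atoms: ozone, [O-][O+]=O
Why: Ozonolysis in which electrophilic ozone attacks the electron-rich trisubstituted alkene far faster than the electron-poor α-methylene aldehyde, so one equivalent unmasks the C10 aldehyde on the non-epimerisable quaternary C1 and PPh3 reduces the ozonide.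

Step 8 (key step)
Reactants: 14 (1S)-3-formyl-1-[(1S,2R,5S)-5-formyl-2-hydroxy-5-methyl-2-(propan-2-yl)cyclopentyl]but-3-en-1-yl 3-methylbutanoate
Product: 15 (3R,3aS,4S,7R,8S,8aS)-3,7,8-trihydroxy-8a-methyl-6-methylidene-3-(propan-2-yl)decahydroazulen-4-yl 3-methylbutanoate
Conditions: TiCl3(DME)1.5 (8 equiv), Zn–Cu couple (20 equiv), DME, reflux 3 h (reagent formation); then 14 added over 10 h at 25 °C (final 0.005 M); aq. K2CO3
Reagents that add atoms: none
Why: McMurry-type intramolecular pinacol coupling in which both aldehydes are reduced to titanium-bound ketyls and couple carbon to carbon (C9–C10), oxophilic titanium directing the enal to react at its carbonyl carbon and not at C14, as known for enal/neopentyl-aldehyde pairs in medium-ring closures; the titanium bridge gives the cis-diol, and the chair-like seven-ring transition state places C10–O axial anti to the angular methyl and C9–O equatorial (the other cis-diol would put C9–O 1,3-diaxial to that methyl), giving 7R,8S in 15.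

Step 9
Reactants: 15 (3R,3aS,4S,7R,8S,8aS)-3,7,8-trihydroxy-8a-methyl-6-methylidene-3-(propan-2-yl)decahydroazulen-4-yl 3-methylbutanoate
Product: 16 CNP0307265.1, (1S,4R,5S,6S,8S,9S,10S)-8,14-epoxy-4,9,10-trihydroxydaucan-6-yl 3-methylbutanoate
Conditions: VO(acac)2 (5 mol %), t-BuOOH (1.5 equiv, in decane), CH2Cl2, 0 → 25 °C
Reagents that add atoms: tert-butyl hydroperoxide, CC(C)(C)OO
Why: Vanadium-catalysed hydroxyl-directed epoxidation in which the allylic C9 hydroxyl and the homoallylic C10 hydroxyl, both on the same face, bind vanadium and deliver the peroxide oxygen to that face of the only alkene, giving the spiro-oxirane with oxygen syn to C9–OH (8S).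

## Compound list

1 | 3-methylcyclopent-2-en-1-one | CC1=CC(=O)CC1 | starting material
2 | 2-methylprop-1-en-1-ylmagnesium bromide | CC(C)=C[Mg]Br | starting material
3 | dimethyl(2-methylprop-1-en-1-yl)aluminium | CC(C)=C[Al](C)C | intermediate
4 | dimethylaluminium (3R)-3-methyl-3-(2-methylprop-1-en-1-yl)cyclopent-1-en-1-olate | C[Al](C)OC1=C[C@@](C)(C=C(C)C)CC1 | intermediate
5 | (2S,3R)-2-(hydroxymethyl)-3-methyl-3-(2-methylprop-1-en-1-yl)cyclopentan-1-one | OC[C@@H]1[C@@](C)(C=C(C)C)CCC1=O | intermediate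
6 | (1R,2S,3R)-2-(hydroxymethyl)-3-methyl-3-(2-methylprop-1-en-1-yl)-1-(propan-2-yl)cyclopentan-1-ol | OC[C@@H]1[C@@](C)(C=C(C)C)CC[C@@]1(O)C(C)C | intermediate
7 | (1R,2R,5R)-2-hydroxy-5-methyl-5-(2-methylprop-1-en-1-yl)-2-(propan-2-yl)cyclopentane-1-carbaldehyde | O=C[C@@H]1[C@@](C)(C=C(C)C)CC[C@@]1(O)C(C)C | intermediate
8 | 3-chloro-2-(chloromethyl)prop-1-ene | ClCC(=C)CCl | starting material
9 | [2-(chloromethyl)prop-2-en-1-yl]zinc chloride | ClCC(=C)C[Zn]Cl | intermediate
10 | (1R,2S,3R)-2-[(1S)-3-(chloromethyl)-1-hydroxybut-3-en-1-yl]-3-methyl-3-(2-methylprop-1-en-1-yl)-1-(propan-2-yl)cyclopentan-1-ol | O[C@@H](CC(=C)CCl)[C@@H]1[C@@](C)(C=C(C)C)CC[C@@]1(O)C(C)C | intermediate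
11 | (1S)-3-(chloromethyl)-1-[(1S,2R,5R)-2-hydroxy-5-methyl-5-(2-methylprop-1-en-1-yl)-2-(propan-2-yl)cyclopentyl]but-3-en-1-yl 3-methylbutanoate | CC(C)CC(=O)O[C@@H](CC(=C)CCl)[C@@H]1[C@@](C)(C=C(C)C)CC[C@@]1(O)C(C)C | intermediate
12 | (1S)-3-formyl-1-[(1S,2R,5R)-2-hydroxy-5-methyl-5-(2-methylprop-1-en-1-yl)-2-(propan-2-yl)cyclopentyl]but-3-en-1-yl 3-methylbutanoate | CC(C)CC(=O)O[C@@H](CC(=C)C=O)[C@@H]1[C@@](C)(C=C(C)C)CC[C@@]1(O)C(C)C | intermediate
13 | (1S)-1-[(1S,2R,5S)-5-(3,3-dimethyl-1,2,4-trioxolan-5-yl)-2-hydroxy-5-methyl-2-(propan-2-yl)cyclopentyl]-3-formylbut-3-en-1-yl 3-methylbutanoate (trioxolane C5 epimers) | CC(C)CC(=O)O[C@@H](CC(=C)C=O)[C@@H]1[C@@](C)(C2OOC(C)(C)O2)CC[C@@]1(O)C(C)C | intermediate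
14 | (1S)-3-formyl-1-[(1S,2R,5S)-5-formyl-2-hydroxy-5-methyl-2-(propan-2-yl)cyclopentyl]but-3-en-1-yl 3-methylbutanoate | CC(C)CC(=O)O[C@@H](CC(=C)C=O)[C@@H]1[C@@](C)(C=O)CC[C@@]1(O)C(C)C | intermediate
15 | (3R,3aS,4S,7R,8S,8aS)-3,7,8-trihydroxy-8a-methyl-6-methylidene-3-(propan-2-yl)decahydroazulen-4-yl 3-methylbutanoate | CC(C)CC(=O)O[C@H]1CC(=C)[C@@H](O)[C@@H](O)[C@@]2(C)CC[C@@](O)(C(C)C)[C@H]12 | intermediate
16 | CNP0307265.1, (1S,4R,5S,6S,8S,9S,10S)-8,14-epoxy-4,9,10-trihydroxydaucan-6-yl 3-methylbutanoate | CC(C)CC(=O)O[C@H]1C[C@]2(CO2)[C@@H](O)[C@@H](O)[C@@]2(C)CC[C@@](O)(C(C)C)[C@H]12 | target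

## Step count and risks

Total steps: 9. Longest linear sequence: 9 steps (1 → 16).

**Step 8 (pinacol ring closure).** Risks are coupling through C14 of the enal, over-reduction to the alkene, and the wrong diol face. The fallback sets out from 14 and returns at 15, taking the enal out of play before the reductive step. Conjugate addition of PhSH (cat. Et3N, CH2Cl2, 0 °C) to 14 gives the saturated dialdehyde (1S)-3-formyl-1-[(1S,2R,5S)-5-formyl-2-hydroxy-5-methyl-2-(propan-2-yl)cyclopentyl]-4-(phenylsulfanyl)butyl 3-methylbutanoate F1 (C8 epimers, of no consequence). SmI2 (THF, t-BuOH, −78 → 0 °C, high dilution) then effects an ordinary aliphatic dialdehyde pinacol cyclisation through a samarium-bridged diketyl, giving the cis-diol sulfide (3R,3aS,4S,7R,8S,8aS)-3,7,8-trihydroxy-8a-methyl-6-[(phenylsulfanyl)methyl]-3-(propan-2-yl)decahydroazulen-4-yl 3-methylbutanoate F2. Oxidation with mCPBA (1.0 equiv, CH2Cl2, −78 °C) gives the sulfoxide (3R,3aS,4S,7R,8S,8aS)-6-[(benzenesulfinyl)methyl]-3,7,8-trihydroxy-8a-methyl-3-(propan-2-yl)decahydroazulen-4-yl 3-methylbutanoate F3. Its thermal syn-elimination (toluene, CaCO3, 110 °C) can only remove the C8 hydrogen and so re-forms the exocyclic alkene of 15.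

**Step 1 (asymmetric conjugate addition/aldol).** Risks are modest enantioselectivity on the five-membered enone and incomplete facial control in the formaldehyde trapping. The fallback sets out from 1 and 2 and returns at 6, replacing catalysis by resolution. Ligand-free addition of 2 to 1 (CuBr·SMe2 10 mol %, THF, −40 °C; then CH2O) gives racemic rac-(2S,3R)-2-(hydroxymethyl)-3-methyl-3-(2-methylprop-1-en-1-yl)cyclopentan-1-one F4. iPrMgCl/CeCl3 as in step 2 gives the racemic diol rac-(1R,2S,3R)-2-(hydroxymethyl)-3-methyl-3-(2-methylprop-1-en-1-yl)-1-(propan-2-yl)cyclopentan-1-ol F5. Acylation of the primary hydroxyl with (1S)-camphanic chloride (pyridine, DMAP, CH2Cl2) gives two diastereomers, separated by crystallisation or chromatography: [(1S,2R,5R)-2-hydroxy-5-methyl-5-(2-methylprop-1-en-1-yl)-2-(propan-2-yl)cyclopentyl]methyl (1S,4R)-4,7,7-trimethyl-3-oxo-2-oxabicyclo[2.2.1]heptane-1-carboxylate F6 and its diastereomer from the antipodal diol, [(1R,2S,5S)-2-hydroxy-5-methyl-5-(2-methylprop-1-en-1-yl)-2-(propan-2-yl)cyclopentyl]methyl (1S,4R)-4,7,7-trimethyl-3-oxo-2-oxabicyclo[2.2.1]heptane-1-carboxylate F7. Saponification of F6 (LiOH, THF/H2O) returns enantiopure 6.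

**Step 2 (isopropyl addition).** Risks are enolisation, retro-aldol and β-hydride reduction at the hindered ketone. The fallback sets out from 5 and returns at 6, using a smaller sp2 nucleophile without β-hydrogens. Isopropenylmagnesium bromide/CeCl3 (THF, −78 °C) gives (1S,2S,3R)-2-(hydroxymethyl)-3-methyl-3-(2-methylprop-1-en-1-yl)-1-(prop-1-en-2-yl)cyclopentan-1-ol F8. Hydrogenation with H2 (1 atm) over RhCl(PPh3)3 in benzene/EtOH reduces the 1,1-disubstituted alkene and leaves the trisubstituted 2-methylpropenyl group, giving 6.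

## Further compounds

F1 | step 8 | (1S)-3-formyl-1-[(1S,2R,5S)-5-formyl-2-hydroxy-5-methyl-2-(propan-2-yl)cyclopentyl]-4-(phenylsulfanyl)butyl 3-methylbutanoate (C3 epimers) | CC(C)CC(=O)O[C@@H](CC(CSc1ccccc1)C=O)[C@@H]1[C@@](C)(C=O)CC[C@@]1(O)C(C)C
F2 | step 8 | (3R,3aS,4S,7R,8S,8aS)-3,7,8-trihydroxy-8a-methyl-6-[(phenylsulfanyl)methyl]-3-(propan-2-yl)decahydroazulen-4-yl 3-methylbutanoate (C6 epimers) | CC(C)CC(=O)O[C@H]1CC(CSc2ccccc2)[C@@H](O)[C@@H](O)[C@@]2(C)CC[C@@](O)(C(C)C)[C@H]12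
F3 | step 8 | (3R,3aS,4S,7R,8S,8aS)-6-[(benzenesulfinyl)methyl]-3,7,8-trihydroxy-8a-methyl-3-(propan-2-yl)decahydroazulen-4-yl 3-methylbutanoate (C6 and sulfur epimers) | CC(C)CC(=O)O[C@H]1CC(CS(=O)c2ccccc2)[C@@H](O)[C@@H](O)[C@@]2(C)CC[C@@](O)(C(C)C)[C@H]12
F4 | step 1 | rac-(2S,3R)-2-(hydroxymethyl)-3-methyl-3-(2-methylprop-1-en-1-yl)cyclopentan-1-one (racemate, one enantiomer drawn) | OC[C@@H]1[C@@](C)(C=C(C)C)CCC1=O
F5 | step 1 | rac-(1R,2S,3R)-2-(hydroxymethyl)-3-methyl-3-(2-methylprop-1-en-1-yl)-1-(propan-2-yl)cyclopentan-1-ol (racemate, one enantiomer drawn) | OC[C@@H]1[C@@](C)(C=C(C)C)CC[C@@]1(O)C(C)C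
F6 | step 1 | [(1S,2R,5R)-2-hydroxy-5-methyl-5-(2-methylprop-1-en-1-yl)-2-(propan-2-yl)cyclopentyl]methyl (1S,4R)-4,7,7-trimethyl-3-oxo-2-oxabicyclo[2.2.1]heptane-1-carboxylate | O=C(OC[C@@H]1[C@@](C)(C=C(C)C)CC[C@@]1(O)C(C)C)[C@@]12CC[C@@](C)(C(=O)O1)C2(C)C
F7 | step 1 | [(1R,2S,5S)-2-hydroxy-5-methyl-5-(2-methylprop-1-en-1-yl)-2-(propan-2-yl)cyclopentyl]methyl (1S,4R)-4,7,7-trimethyl-3-oxo-2-oxabicyclo[2.2.1]heptane-1-carboxylate | O=C(OC[C@H]1[C@](C)(C=C(C)C)CC[C@]1(O)C(C)C)[C@@]12CC[C@@](C)(C(=O)O1)C2(C)C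
F8 | step 2 | (1S,2S,3R)-2-(hydroxymethyl)-3-methyl-3-(2-methylprop-1-en-1-yl)-1-(prop-1-en-2-yl)cyclopentan-1-ol | OC[C@@H]1[C@@](C)(C=C(C)C)CC[C@@]1(O)C(C)=C
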